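**Retrosynthetic overview**

1. Feature: in the lactone O1–C2(=O)–C3–C4–C5, C3 is a tertiary α-hydroxy ester carbon that carries the ring A benzyl CH2. This is the pattern left by a 1,2-benzyl shift in a 1,2-diketone after the C5 hydroxyl has added to the benzyl-bearing ketone.
2. Target 26 ⇐ tris-silyl ether 25 ⇐ hydroxy 1,2-diketone 23; this one step makes the O1–C2 and C3–CH2(ring A) bonds, the lactone ring and the C3 stereocentre.
3. 23 ⇐ bis-TBS diketone 22 ⇐ internal alkyne 21 (oxidation) ⇐ terminal alkyne 19 + ring A benzylic bromide 4.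
4. 19 ⇐ aldehyde 18 ⇐ Weinreb amide 16 ⇐ Evans syn aldol of imide 11 with TIPS-vanillin 2, which sets C4 and the carbinol carbon.
5. Ring order: rings A and B come from vanillin; the lactone is the only ring made and is closed last, in the key step.

Key step: step 15

Remark: the target is read as (3S,4R) with an (R) carbinol carbon, i.e. benzyl trans and hydroxyl cis to the C4 substituent; this requires the (2R,3R) syn aldol product from the (R)-auxiliary.
Remark: hydroxy diketone 23 is drawn as the open diketo form; in solution it is expected to be a mixture of this form, its benzylic enol and the five-membered hemiketal 24.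
Abbreviations: TBS = tert-butyldimethylsilyl, TIPS = triisopropylsilyl, Ar = 3-methoxy-4-(triisopropylsilyloxy)phenyl.

**Route**

Step 1
Reactants: 1 vanillin
Product: 2 3-methoxy-4-(triisopropylsilyloxy)benzaldehyde
Conditions: TIPSCl, imidazole, DMF, rt
Reagents that add atoms: chlorotriisopropylsilane, CC(C)[Si](Cl)(C(C)C)C(C)C
Why: Imidazole-promoted silylation of the phenol gives an aryl TIPS ether that should tolerate the later boron, aluminium, lithium and permanganate reagents and is removed by fluoride at the end.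

Step 2
Reactants: 2 3-methoxy-4-(triisopropylsilyloxy)benzaldehyde
Product: 3 [3-methoxy-4-(triisopropylsilyloxy)phenyl]methanol
Conditions: NaBH4, MeOH, 0 °C
Reagents that add atoms: none
Why: Borohydride reduction of the aryl aldehyde to the benzylic alcohol leaves the aryl silyl ether untouched.

Step 3
Reactants: 3 [3-methoxy-4-(triisopropylsilyloxy)phenyl]methanol
Product: 4 4-(bromomethyl)-2-methoxy-1-(triisopropylsilyloxy)benzene
Conditions: CBr4, PPh3, CH2Cl2, 0 °C
Reagents that add atoms: tetrabromomethane, BrC(Br)(Br)Br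
Why: The Appel reaction makes the benzylic bromide under neutral conditions, avoiding acid that could ionise this electron-rich benzylic position; the bromide is used soon after it is made.

Step 4
Reactants: 5 methyl 3-hydroxypropanoate
Product: 6 methyl 3-(tert-butyldimethylsilyloxy)propanoate
Conditions: TBSCl, imidazole, CH2Cl2, rt
Reagents that add atoms: tert-butylchlorodimethylsilane, CC(C)(C)[Si](C)(C)Cl
Why: Standard silylation of the primary alcohol; a primary TBS ether is chosen for the future lactone CH2–O because it can later be cleaved beside a hindered secondary TBS ether.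

Step 5
Reactants: 6 methyl 3-(tert-butyldimethylsilyloxy)propanoate
Product: 8 3-(tert-butyldimethylsilyloxy)propanoic acid, via lithium carboxylate 7 (not isolated)
Conditions: LiOH, THF/H2O, 0 °C → rt; then 1 M HCl to pH 4, 0 °C
Reagents that add atoms: lithium hydroxide, [Li+].[OH-]
Why: Saponification of the methyl ester at low temperature followed by mild acidification, which the primary TBS ether should withstand.

Step 6
Reactants: 8 3-(tert-butyldimethylsilyloxy)propanoic acid; 9 (R)-4-benzyl-2-oxazolidinone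
Product: 11 (R)-4-benzyl-3-[3-(tert-butyldimethylsilyloxy)propanoyl]oxazolidin-2-one, via mixed pivalic anhydride 10 (not isolated)
Conditions: t-BuCOCl, Et3N, THF, −20 °C; then 9, LiCl, −20 °C → rt
Reagents that add atoms: none
Why: N-acylation of the oxazolidinone through the mixed pivalic anhydride with LiCl/Et3N activation avoids strong base and an acid chloride of the β-silyloxy acid.

Step 7
Reactants: 11 (R)-4-benzyl-3-[3-(tert-butyldimethylsilyloxy)propanoyl]oxazolidin-2-one; 2 3-methoxy-4-(triisopropylsilyloxy)benzaldehyde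
Product: 14 (R)-4-benzyl-3-[(2R,3R)-2-[(tert-butyldimethylsilyloxy)methyl]-3-hydroxy-3-Ar-propanoyl]oxazolidin-2-one, via boron enolate 12 (not isolated), via boron aldolate 13 (not isolated)
Conditions: Bu2BOTf, i-Pr2NEt, CH2Cl2, 0 °C; 2, −78 → 0 °C; then pH 7 phosphate buffer, MeOH, 30% H2O2, 0 °C
Reagents that add atoms: none
Why: Evans syn aldol reaction in which the Z boron enolate reacts through a Zimmerman–Traxler chair on the enolate face left open by the benzyl group of the (R)-auxiliary, setting C4 and the carbinol carbon as the (2R,3R) syn pair, while the covalent boron enolate should not expel the β-silyloxy group.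

Step 8
Reactants: 14 (R)-4-benzyl-3-[(2R,3R)-2-[(tert-butyldimethylsilyloxy)methyl]-3-hydroxy-3-Ar-propanoyl]oxazolidin-2-one
Product: 15 (2R,3R)-2-[(tert-butyldimethylsilyloxy)methyl]-3-hydroxy-N-methoxy-N-methyl-3-Ar-propanamide
Conditions: MeONHMe·HCl, AlMe3, CH2Cl2, −15 → 0 °C; aq. KNaC4H4O6
Reagents that add atoms: N,O-dimethylhydroxylamine hydrochloride, CNOC.Cl
Why: Weinreb transamidation with the chloroaluminium amide, directed to the exocyclic carbonyl by the aluminium alkoxide of the free β-hydroxyl, releases the auxiliary without touching the two stereocentres.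

Step 9
Reactants: 15 (2R,3R)-2-[(tert-butyldimethylsilyloxy)methyl]-3-hydroxy-N-methoxy-N-methyl-3-Ar-propanamide
Product: 16 (2R,3R)-3-(tert-butyldimethylsilyloxy)-2-[(tert-butyldimethylsilyloxy)methyl]-N-methoxy-N-methyl-3-Ar-propanamide
Conditions: TBSOTf, 2,6-lutidine, CH2Cl2, −78 → 0 °C
Reagents that add atoms: tert-butyldimethylsilyl triflate, CC(C)(C)[Si](C)(C)OS(=O)(=O)C(F)(F)F
Why: Silyl triflate with 2,6-lutidine silylates the hindered benzylic hydroxyl without retro-aldol cleavage; this group later keeps the carbinol oxygen out of hemiketal formation and shields one face next to C4.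

Step 10
Reactants: 16 (2R,3R)-3-(tert-butyldimethylsilyloxy)-2-[(tert-butyldimethylsilyloxy)methyl]-N-methoxy-N-methyl-3-Ar-propanamide
Product: 18 (2R,3R)-3-(tert-butyldimethylsilyloxy)-2-[(tert-butyldimethylsilyloxy)methyl]-3-Ar-propanal, via aluminium hemiaminal 17 (not isolated)
Conditions: i-Bu2AlH, THF, −78 °C; aq. KNaC4H4O6
Reagents that add atoms: none
Why: Reduction of the Weinreb amide stops at the chelated tetrahedral aluminium adduct, which gives the aldehyde only on work-up, and no alkoxide is ever formed next to the primary silyl ether, so a silyl shift between the two CH2–O arms that would scramble C4 cannot occur.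

Step 11
Reactants: 18 (2R,3R)-3-(tert-butyldimethylsilyloxy)-2-[(tert-butyldimethylsilyloxy)methyl]-3-Ar-propanal
Product: 19 4-[(1R,2R)-1-(tert-butyldimethylsilyloxy)-2-[(tert-butyldimethylsilyloxy)methyl]but-3-yn-1-yl]-2-methoxy-1-(triisopropylsilyloxy)benzene
Conditions: dimethyl (1-diazo-2-oxopropyl)phosphonate, K2CO3, MeOH, 0 °C → rt
Reagents that add atoms: dimethyl (1-diazo-2-oxopropyl)phosphonate, CC(=O)C(=[N+]=[N-])P(=O)(OC)OC
Why: Seyferth–Gilbert homologation with the Ohira–Bestmann reagent converts the freshly made aldehyde into the terminal alkyne; addition of the diazophosphonate anion should outrun enolisation of the α-branched aldehyde, and the hindered aryl TIPS ethers should tolerate cold K2CO3/MeOH for the short time needed.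

Step 12
Reactants: 19 4-[(1R,2R)-1-(tert-butyldimethylsilyloxy)-2-[(tert-butyldimethylsilyloxy)methyl]but-3-yn-1-yl]-2-methoxy-1-(triisopropylsilyloxy)benzene; 4 4-(bromomethyl)-2-methoxy-1-(triisopropylsilyloxy)benzene
Product: 21 4-[(1R,2R)-1-(tert-butyldimethylsilyloxy)-2-[(tert-butyldimethylsilyloxy)methyl]-5-Ar-pent-3-yn-1-yl]-2-methoxy-1-(triisopropylsilyloxy)benzene, via lithium acetylide 20 (not isolated)
Conditions: n-BuLi, THF, −78 °C; then 4, DMPU, −78 → 0 °C
Reagents that add atoms: none
Why: SN2 alkylation of the lithium acetylide with the very reactive electron-rich benzylic bromide joins the alkyne terminus to the ring A benzylic carbon; the acetylide is not basic enough to isomerise the benzylic propargylic CH2 of the product.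

Step 13
Reactants: 21 4-[(1R,2R)-1-(tert-butyldimethylsilyloxy)-2-[(tert-butyldimethylsilyloxy)methyl]-5-Ar-pent-3-yn-1-yl]-2-methoxy-1-(triisopropylsilyloxy)benzene
Product: 22 (4R,5R)-5-(tert-butyldimethylsilyloxy)-4-[(tert-butyldimethylsilyloxy)methyl]-1,5-bis[3-methoxy-4-(triisopropylsilyloxy)phenyl]pentane-2,3-dione
Conditions: KMnO4, NaHCO3, MgSO4, acetone/H2O, 0 °C → rt
Reagents that add atoms: potassium permanganate KMnO4, [K+].[O-][Mn](=O)(=O)=O
Why: Permanganate oxidation of an internal alkyne to the 1,2-diketone under MgSO4/NaHCO3 buffering is chosen because RuO4 would degrade the electron-rich arenes and because near-neutral conditions spare the silyl ethers and the acidic C4–H.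

Step 14
Reactants: 22 (4R,5R)-5-(tert-butyldimethylsilyloxy)-4-[(tert-butyldimethylsilyloxy)methyl]-1,5-bis[3-methoxy-4-(triisopropylsilyloxy)phenyl]pentane-2,3-dione
Product: 23 (4R,5R)-5-(tert-butyldimethylsilyloxy)-4-(hydroxymethyl)-1,5-bis[3-methoxy-4-(triisopropylsilyloxy)phenyl]pentane-2,3-dione
Conditions: HF·pyridine, pyridine, THF, 0 °C
Reagents that add atoms: none
Why: Buffered HF·pyridine should cleave the unhindered primary TBS ether much faster than the hindered secondary benzylic one, and aryl TIPS ethers, which are labile to basic fluoride, react slowly under these weakly acidic conditions.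

Step 15
Reactants: 23 (4R,5R)-5-(tert-butyldimethylsilyloxy)-4-(hydroxymethyl)-1,5-bis[3-methoxy-4-(triisopropylsilyloxy)phenyl]pentane-2,3-dione
Product: 25 (3S,4R)-4-[(R)-(tert-butyldimethylsilyloxy)(Ar)methyl]-3-hydroxy-3-[3-methoxy-4-(triisopropylsilyloxy)benzyl]dihydrofuran-2(3H)-one, via cyclic hemiketal 24 (not isolated)
Conditions: Al(Ot-Bu)3 (1.1 equiv), toluene, rt → 50 °C; aq. KNaC4H4O6
Reagents that add atoms: none
Why: Proposed new method: the primary hydroxyl of 23 adds reversibly to the benzyl-bearing ketone (5-exo-trig; the four-membered alternative at the nearer ketone is out of reach) to give hemiketal 24, whose aluminium alkoxide is chelated to the neighbouring ring ketone, and the electron-rich benzyl group then shifts suprafacially to that ketone carbon, so that the hemiketal carbon becomes the lactone carbonyl C2 (O1–C2 bond) and the former ketone carbon becomes the carbinol C3 (C3–CH2 bond). The closest known reactions are the benzilic ester rearrangement of 1,2-diketones with alkoxides and the aluminium-alkoxide-mediated α-ketol rearrangement of 2-hydroxyfuran-3(2H)-ones; the intramolecular, lactone-forming variant with a migrating benzyl group is not established. The shift gains ester resonance and is irreversible, whereas the hemiketal epimers, the open diketone and its benzylic enol interconvert, so the outcome is decided in the migration step. The new stereocentre C3 is controlled by C4: the benzyl group should cross on the ring face anti to the bulky silyloxy(aryl)methyl group, which places benzyl trans and hydroxyl cis to that group as in the (3S) target. The step needs migration to outrun enolisation towards C4 (epimerisation or loss of the β-silyloxy group) and any hydride reduction of the diketone; a non-basic aluminium alkoxide with no α-hydrogen to transfer, the chelate that aligns the pseudo-axial benzyl group with the ketone π* orbital, and the silyl ether that stops the carbinol oxygen from forming a rival hemiketal are meant to secure this.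

Step 16
Reactants: 25 (3S,4R)-4-[(R)-(tert-butyldimethylsilyloxy)(Ar)methyl]-3-hydroxy-3-[3-methoxy-4-(triisopropylsilyloxy)benzyl]dihydrofuran-2(3H)-one
Product: 26 (3S,4R)-3-hydroxy-4-[(R)-hydroxy(4-hydroxy-3-methoxyphenyl)methyl]-3-(4-hydroxy-3-methoxybenzyl)dihydrofuran-2(3H)-one
Conditions: Bu4NF, AcOH (1:1), THF, 0 °C → rt
Reagents that add atoms: none
Why: Fluoride cleaves the two aryl TIPS ethers and the secondary TBS ether, while acetic acid keeps the phenols protonated, which should suppress quinone methide formation at the p-hydroxybenzylic carbinol and opening of the lactone.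

**Compound list**

1 | vanillin | COc1cc(C=O)ccc1O | starting material
2 | 3-methoxy-4-(triisopropylsilyloxy)benzaldehyde | COc1cc(C=O)ccc1O[Si](C(C)C)(C(C)C)C(C)C | intermediate
3 | [3-methoxy-4-(triisopropylsilyloxy)phenyl]methanol | COc1cc(CO)ccc1O[Si](C(C)C)(C(C)C)C(C)C | intermediate
4 | 4-(bromomethyl)-2-methoxy-1-(triisopropylsilyloxy)benzene (ring A bromide) | COc1cc(CBr)ccc1O[Si](C(C)C)(C(C)C)C(C)C | intermediate
5 | methyl 3-hydroxypropanoate | COC(=O)CCO | starting material
6 | methyl 3-(tert-butyldimethylsilyloxy)propanoate | COC(=O)CCO[Si](C)(C)C(C)(C)C | intermediate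
7 | lithium 3-(tert-butyldimethylsilyloxy)propanoate (formed in the flask) | [Li+].[O-]C(=O)CCO[Si](C)(C)C(C)(C)C | intermediate
8 | 3-(tert-butyldimethylsilyloxy)propanoic acid | OC(=O)CCO[Si](C)(C)C(C)(C)C | intermediate
9 | (R)-4-benzyl-2-oxazolidinone | O=C1N[C@H](Cc2ccccc2)CO1 | starting material
10 | 3-(tert-butyldimethylsilyloxy)propanoic pivalic anhydride (formed in the flask) | CC(C)(C)C(=O)OC(=O)CCO[Si](C)(C)C(C)(C)C | intermediate
11 | (R)-4-benzyl-3-[3-(tert-butyldimethylsilyloxy)propanoyl]oxazolidin-2-one | O=C(CCO[Si](C)(C)C(C)(C)C)N1[C@H](Cc2ccccc2)COC1=O | intermediate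
12 | (Z)-dibutylboron enolate of 11 (formed in the flask) | CCCCB(CCCC)O/C(=C\CO[Si](C)(C)C(C)(C)C)N1[C@H](Cc2ccccc2)COC1=O | intermediate
13 | dibutylboron aldolate of 14 (formed in the flask) | O=C([C@H](CO[Si](C)(C)C(C)(C)C)[C@@H](OB(CCCC)CCCC)c1ccc(O[Si](C(C)C)(C(C)C)C(C)C)c(OC)c1)N1[C@H](Cc2ccccc2)COC1=O | intermediate
14 | (R)-4-benzyl-3-[(2R,3R)-2-[(tert-butyldimethylsilyloxy)methyl]-3-hydroxy-3-[3-methoxy-4-(triisopropylsilyloxy)phenyl]propanoyl]oxazolidin-2-one | O=C([C@H](CO[Si](C)(C)C(C)(C)C)[C@@H](O)c1ccc(O[Si](C(C)C)(C(C)C)C(C)C)c(OC)c1)N1[C@H](Cc2ccccc2)COC1=O | intermediate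
15 | (2R,3R)-2-[(tert-butyldimethylsilyloxy)methyl]-3-hydroxy-N-methoxy-3-[3-methoxy-4-(triisopropylsilyloxy)phenyl]-N-methylpropanamide | CON(C)C(=O)[C@H](CO[Si](C)(C)C(C)(C)C)[C@@H](O)c1ccc(O[Si](C(C)C)(C(C)C)C(C)C)c(OC)c1 | intermediate
16 | (2R,3R)-3-(tert-butyldimethylsilyloxy)-2-[(tert-butyldimethylsilyloxy)methyl]-N-methoxy-3-[3-methoxy-4-(triisopropylsilyloxy)phenyl]-N-methylpropanamide | CON(C)C(=O)[C@H](CO[Si](C)(C)C(C)(C)C)[C@@H](O[Si](C)(C)C(C)(C)C)c1ccc(O[Si](C(C)C)(C(C)C)C(C)C)c(OC)c1 | intermediate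
17 | diisobutylaluminium hemiaminal of 16 (formed in the flask, hemiaminal carbon undefined) | CON(C)C(O[Al](CC(C)C)CC(C)C)[C@H](CO[Si](C)(C)C(C)(C)C)[C@@H](O[Si](C)(C)C(C)(C)C)c1ccc(O[Si](C(C)C)(C(C)C)C(C)C)c(OC)c1 | intermediate
18 | (2R,3R)-3-(tert-butyldimethylsilyloxy)-2-[(tert-butyldimethylsilyloxy)methyl]-3-[3-methoxy-4-(triisopropylsilyloxy)phenyl]propanal | O=C[C@H](CO[Si](C)(C)C(C)(C)C)[C@@H](O[Si](C)(C)C(C)(C)C)c1ccc(O[Si](C(C)C)(C(C)C)C(C)C)c(OC)c1 | intermediate
19 | 4-[(1R,2R)-1-(tert-butyldimethylsilyloxy)-2-[(tert-butyldimethylsilyloxy)methyl]but-3-yn-1-yl]-2-methoxy-1-(triisopropylsilyloxy)benzene | C#C[C@H](CO[Si](C)(C)C(C)(C)C)[C@@H](O[Si](C)(C)C(C)(C)C)c1ccc(O[Si](C(C)C)(C(C)C)C(C)C)c(OC)c1 | intermediate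
20 | lithium acetylide of 19 (formed in the flask) | [Li]C#C[C@H](CO[Si](C)(C)C(C)(C)C)[C@@H](O[Si](C)(C)C(C)(C)C)c1ccc(O[Si](C(C)C)(C(C)C)C(C)C)c(OC)c1 | intermediate
21 | 4-[(1R,2R)-1-(tert-butyldimethylsilyloxy)-2-[(tert-butyldimethylsilyloxy)methyl]-5-[3-methoxy-4-(triisopropylsilyloxy)phenyl]pent-3-yn-1-yl]-2-methoxy-1-(triisopropylsilyloxy)benzene | COc1cc(CC#C[C@H](CO[Si](C)(C)C(C)(C)C)[C@@H](O[Si](C)(C)C(C)(C)C)c2ccc(O[Si](C(C)C)(C(C)C)C(C)C)c(OC)c2)ccc1O[Si](C(C)C)(C(C)C)C(C)C | intermediate
22 | (4R,5R)-5-(tert-butyldimethylsilyloxy)-4-[(tert-butyldimethylsilyloxy)methyl]-1,5-bis[3-methoxy-4-(triisopropylsilyloxy)phenyl]pentane-2,3-dione | COc1cc(CC(=O)C(=O)[C@H](CO[Si](C)(C)C(C)(C)C)[C@@H](O[Si](C)(C)C(C)(C)C)c2ccc(O[Si](C(C)C)(C(C)C)C(C)C)c(OC)c2)ccc1O[Si](C(C)C)(C(C)C)C(C)C | intermediate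
23 | (4R,5R)-5-(tert-butyldimethylsilyloxy)-4-(hydroxymethyl)-1,5-bis[3-methoxy-4-(triisopropylsilyloxy)phenyl]pentane-2,3-dione (key-step precursor) | COc1cc(CC(=O)C(=O)[C@H](CO)[C@@H](O[Si](C)(C)C(C)(C)C)c2ccc(O[Si](C(C)C)(C(C)C)C(C)C)c(OC)c2)ccc1O[Si](C(C)C)(C(C)C)C(C)C | intermediate
24 | (4R)-4-[(R)-(tert-butyldimethylsilyloxy)[3-methoxy-4-(triisopropylsilyloxy)phenyl]methyl]-2-hydroxy-2-[3-methoxy-4-(triisopropylsilyloxy)benzyl]dihydrofuran-3(2H)-one (formed in the flask, both C2 epimers) | COc1cc(CC2(O)OC[C@H]([C@@H](O[Si](C)(C)C(C)(C)C)c3ccc(O[Si](C(C)C)(C(C)C)C(C)C)c(OC)c3)C2=O)ccc1O[Si](C(C)C)(C(C)C)C(C)C | intermediate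
25 | (3S,4R)-4-[(R)-(tert-butyldimethylsilyloxy)[3-methoxy-4-(triisopropylsilyloxy)phenyl]methyl]-3-hydroxy-3-[3-methoxy-4-(triisopropylsilyloxy)benzyl]dihydrofuran-2(3H)-one | COc1cc(C[C@@]2(O)C(=O)OC[C@@H]2[C@@H](O[Si](C)(C)C(C)(C)C)c2ccc(O[Si](C(C)C)(C(C)C)C(C)C)c(OC)c2)ccc1O[Si](C(C)C)(C(C)C)C(C)C | intermediate
26 | (3S,4R)-3-hydroxy-4-[(R)-hydroxy(4-hydroxy-3-methoxyphenyl)methyl]-3-(4-hydroxy-3-methoxybenzyl)dihydrofuran-2(3H)-one (CNP0352022.1) | COc1cc(C[C@@]2(O)C(=O)OC[C@@H]2[C@@H](O)c2ccc(O)c(OC)c2)ccc1O | target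

**Step count and risks**

Total step count: 16. Longest linear sequence: 13 steps (5 → 26, steps 4 to 16).

Steps most likely to fail:

1. Step 15 (proposed new method). The substrate may rest as the aluminium chelate of its benzylic enol instead of migrating, enolisation towards C4 may epimerise C4 or expel silanolate, or the benzyl group may cross on the face syn to the C4 substituent. The fallback uses known chemistry, sets out from terminal alkyne 19 and returns at 25. Anti-Markovnikov hydroboration of 19 with dicyclohexylborane and oxidation with NaBO3 would give the homologous aldehyde F1. NaClO2/NaH2PO4 with 2-methyl-2-butene would oxidise it to the carboxylic acid F2. HF·pyridine/pyridine would free the primary hydroxyl to give the hydroxy acid F3, which should close on standing or with a trace of acid to the γ-lactone F4. KN(SiMe3)2 followed by 3-phenyl-2-(phenylsulfonyl)oxaziridine would hydroxylate C3 to give the α-hydroxy lactone F5, whose C3 configuration is of no consequence. Two equivalents of LiN(i-Pr)2 in THF/DMPU at −78 °C would give the dilithium enediolate F6, and bromide 4 should alkylate it anti to the C4 substituent to give 25, with the same trans benzyl/cis hydroxyl arrangement.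

2. Step 13. Permanganate may over-oxidise by attacking the benzylic enol of the product and cleaving the C1–C2 or C2–C3 bond, or the hindered alkyne may react too slowly. The fallback sets out from alkyne 21 and returns at 22. Semihydrogenation (H2, Pd/CaCO3 poisoned with Pb(OAc)2, quinoline) would give the (Z)-alkene F7. OsO4 (catalytic) with N-methylmorpholine N-oxide would give the syn diol F8 as a diastereomer mixture that does not matter. A double Swern oxidation ((COCl)2, DMSO, then Et3N, −78 °C) would take both secondary alcohols to the diketone 22 without C–C cleavage.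

3. Step 14. Selectivity among the four silyl ethers may be lost (cleavage of the secondary TBS or an aryl TIPS ether), or the diketone may epimerise or undergo β-elimination during the desilylation. The fallback sets out from alkyne 21 and returns at 23; it moves the differentiating desilylation to the robust alkyne stage and leaves only a much more labile group for the diketone stage. HF·pyridine/pyridine on 21 would give the homopropargylic alcohol F9. Et3SiCl/imidazole would give the triethylsilyl ether F10. Buffered KMnO4 as in step 13 would give the triethylsilyl-protected diketone F11. AcOH/THF/H2O at rt should then remove only the primary triethylsilyl group to give 23.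

Further compounds
F1 | step 15 | homologous aldehyde (3R,4R)-4-(tert-butyldimethylsilyloxy)-3-[(tert-butyldimethylsilyloxy)methyl]-4-[3-methoxy-4-(triisopropylsilyloxy)phenyl]butanal | O=CC[C@H](CO[Si](C)(C)C(C)(C)C)[C@@H](O[Si](C)(C)C(C)(C)C)c1ccc(O[Si](C(C)C)(C(C)C)C(C)C)c(OC)c1
F2 | step 15 | carboxylic acid (3R,4R)-4-(tert-butyldimethylsilyloxy)-3-[(tert-butyldimethylsilyloxy)methyl]-4-[3-methoxy-4-(triisopropylsilyloxy)phenyl]butanoic acid | OC(=O)C[C@H](CO[Si](C)(C)C(C)(C)C)[C@@H](O[Si](C)(C)C(C)(C)C)c1ccc(O[Si](C(C)C)(C(C)C)C(C)C)c(OC)c1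
F3 | step 15 | hydroxy acid (3R,4R)-4-(tert-butyldimethylsilyloxy)-3-(hydroxymethyl)-4-[3-methoxy-4-(triisopropylsilyloxy)phenyl]butanoic acid | OC(=O)C[C@H](CO)[C@@H](O[Si](C)(C)C(C)(C)C)c1ccc(O[Si](C(C)C)(C(C)C)C(C)C)c(OC)c1
F4 | step 15 | γ-lactone (4R)-4-[(R)-(tert-butyldimethylsilyloxy)[3-methoxy-4-(triisopropylsilyloxy)phenyl]methyl]dihydrofuran-2(3H)-one | O=C1C[C@@H]([C@@H](O[Si](C)(C)C(C)(C)C)c2ccc(O[Si](C(C)C)(C(C)C)C(C)C)c(OC)c2)CO1
F5 | step 15 | α-hydroxy lactone, the 3-hydroxy derivative of F4 (C3 epimers, other centres as in F4) | OC1C(=O)OC[C@@H]1[C@@H](O[Si](C)(C)C(C)(C)C)c1ccc(O[Si](C(C)C)(C(C)C)C(C)C)c(OC)c1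
F6 | step 15 | dilithium enediolate of F5 | [Li]OC1=C(O[Li])[C@@H]([C@@H](O[Si](C)(C)C(C)(C)C)c2ccc(O[Si](C(C)C)(C(C)C)C(C)C)c(OC)c2)CO1
F7 | step 13 | (Z)-alkene from semihydrogenation of 21 | COc1cc(C/C=C\[C@H](CO[Si](C)(C)C(C)(C)C)[C@@H](O[Si](C)(C)C(C)(C)C)c2ccc(O[Si](C(C)C)(C(C)C)C(C)C)c(OC)c2)ccc1O[Si](C(C)C)(C(C)C)C(C)C
F8 | step 13 | syn diol from dihydroxylation of F7 (diol carbons as a diastereomer mixture) | COc1cc(CC(O)C(O)[C@H](CO[Si](C)(C)C(C)(C)C)[C@@H](O[Si](C)(C)C(C)(C)C)c2ccc(O[Si](C(C)C)(C(C)C)C(C)C)c(OC)c2)ccc1O[Si](C(C)C)(C(C)C)C(C)C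
F9 | step 14 | homopropargylic alcohol, 21 with the primary silyl group removed | COc1cc(CC#C[C@H](CO)[C@@H](O[Si](C)(C)C(C)(C)C)c2ccc(O[Si](C(C)C)(C(C)C)C(C)C)c(OC)c2)ccc1O[Si](C(C)C)(C(C)C)C(C)C
F10 | step 14 | triethylsilyl ether of F9 | COc1cc(CC#C[C@H](CO[Si](CC)(CC)CC)[C@@H](O[Si](C)(C)C(C)(C)C)c2ccc(O[Si](C(C)C)(C(C)C)C(C)C)c(OC)c2)ccc1O[Si](C(C)C)(C(C)C)C(C)C
F11 | step 14 | triethylsilyl-protected diketone, 23 with the primary hydroxyl as its triethylsilyl ether | COc1cc(CC(=O)C(=O)[C@H](CO[Si](CC)(CC)CC)[C@@H](O[Si](C)(C)C(C)(C)C)c2ccc(O[Si](C(C)C)(C(C)C)C(C)C)c(OC)c2)ccc1O[Si](C(C)C)(C(C)C)C(C)C
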